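**Retrosynthetic overview**
- Target ⇐ its C11 aldehyde (last-step Luche reduction); the aldehyde keeps the C3=C4 enol ether inert to acid and oxidants until the end.
- 7β-OH / 8α-OH / 10-O-coumaroyl ⇐ 7β,8β-epoxide of the Δ7 allylic p-coumarate, opened at C8 with inversion by the neighbouring ester carbonyl; the coumarate comes from a Mitsunobu reaction on C10–OH.
- C1 acylal C–O bond and side-chain CH2–CH(Me)Et C–C bond ⇐ one photochemical Wolff rearrangement of the diazoketone from (S)-2-methylbutanoic acid, with the ketene trapped by the C1 lactol (key step).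
- Lactol aldehyde ⇐ genipin by silylation, DIBAL reduction and MnO2 oxidation.
- Rings: the cis-fused cyclopenta[c]pyran core (C1, C5, C9) is bought intact in genipin and no core ring is built; the only rings made are transient, first the oxirane and then the spiro-dioxolanylium, both in step 8.

Assumption: iridoid numbering is used (C1, O2, C3–C11; H-5 and H-9 are β), "genipin-11-al" means genipin with the C4 CO2Me replaced by CHO, and genipin, (S)-2-methylbutanoic acid and (E)-p-coumaric acid are bought.

**Step 1**
Reactants: 1 genipin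
Product: 3 1-O-TMS-10-O-TBS-genipin, via 10-O-TBS-genipin 2 (not isolated)
Conditions: TBSCl (1.05 eq), imidazole (3 eq), DMF, 0 °C; then TMSCl (1.3 eq), 0 °C → rt
Reagents that add atoms: tert-butyldimethylsilyl chloride CC(C)(C)[Si](C)(C)Cl; trimethylsilyl chloride C[Si](C)(C)Cl
Why: Imidazole-mediated silylation with TBSCl is kinetically selective for the primary allylic C10–OH, and the small TMSCl then caps the hemiacetal OH of the predominant 1β-lactol with retention (silyl ether formation), blocking ring opening before hydride reduction.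

**Step 2**
Reactants: 3 1-O-TMS-10-O-TBS-genipin
Product: 4 1-O-TMS-10-O-TBS-genipin-11-ol (C4 CO2Me reduced to CH2OH)
Conditions: DIBAL-H (2.5 eq), CH2Cl2, −78 °C; Rochelle salt work-up; used crude
Reagents that add atoms: none
Why: DIBAL-H 1,2-reduction of the β-alkoxyacrylate (vinylogous carbonate) ester gives the allylic alcohol at −78 °C, and with both hydroxyls silylated the lactol cannot open, so no stereocentre is touched.

**Step 3**
Reactants: 4 1-O-TMS-10-O-TBS-genipin-11-ol
Product: 6 10-O-TBS-genipin-11-al (1β-OH lactol), via 1-O-TMS-10-O-TBS-genipin-11-al 5 (not isolated)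
Conditions: MnO2 (15 eq), CH2Cl2, rt; filter; then 10% aq. citric acid, THF, 0 °C
Reagents that add atoms: none
Why: MnO2 allylic oxidation of the highly activated 3-alkoxyallylic alcohol gives the push–pull β-alkoxy enal, and dilute citric acid then hydrolyses only the labile anomeric TMS ether while the primary TBS ether survives.

**Step 4**
Reactants: 7 (S)-2-methylbutanoic acid
Product: 9 (3S)-1-diazo-3-methylpentan-2-one, via (S)-2-methylbutanoyl chloride 8 (not isolated)
Conditions: (COCl)2, cat. DMF, CH2Cl2, 0 °C → rt; evaporate; then CH2N2 (2.5 eq), Et2O, 0 °C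
Reagents that add atoms: diazomethane C=[N+]=[N-]
Why: Arndt–Eistert acylation of diazomethane by the acid chloride (the second equivalent scavenges HCl as MeCl) runs without amine base, so the α-stereocentre bought in 7 is not enolised.

**Step 5**
Reactants: 6 10-O-TBS-genipin-11-al (limiting), 9 (3S)-1-diazo-3-methylpentan-2-one (2.5 eq)
Product: 11 1β-O-[(3S)-3-methylpentanoyl]-10-O-TBS-genipin-11-al, via (S)-sec-butylketene 10 (not isolated)
Conditions: hν (370 nm LED), DMAP (10 mol%), CH2Cl2, 20 °C, 9 added over 2 h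
Reagents that add atoms: none
Why: Proposed new method: photochemical Wolff rearrangement of 9 (N2 loss with 1,2-shift of the stereogenic sec-butyl carbon with retention) gives ketene 10 at a low, photon-limited concentration that suppresses dimerisation, DMAP converts it into an acylpyridinium enolate that is protonated and then acylated by the acidic hemiacetal O–H of the limiting lactol, and this forms the C1–O acylal bond and the side-chain CH2–CH bond in one event without opening the ring, with C1 fixed as the substrate-preferred β (pseudoaxial, H-1/H-9 trans) anomer; the closest known chemistry is the photochemical Arndt–Eistert esterification of simple alcohols used in excess and DMAP-catalysed ketene O-acylation, which to my knowledge have not been applied to a ring-chain tautomeric hemiacetal as limiting reagent to make an acylal.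

**Step 6**
Reactants: 11 1β-O-[(3S)-3-methylpentanoyl]-10-O-TBS-genipin-11-al
Product: 12 1β-O-[(3S)-3-methylpentanoyl]-genipin-11-al (C10–OH free)
Conditions: Et3N·3HF (5 eq), THF, rt
Reagents that add atoms: none
Why: Fluoride cleavage of the primary TBS ether with nearly neutral Et3N·3HF leaves the acylal, the enal and the alkene intact (silyl ether deprotection).

**Step 7**
Reactants: 12 1β-O-[(3S)-3-methylpentanoyl]-genipin-11-al, 13 (E)-p-coumaric acid
Product: 14 10-O-[(E)-p-coumaroyl]-1β-O-[(3S)-3-methylpentanoyl]-genipin-11-al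
Conditions: PPh3 (1.3 eq), DIAD (1.3 eq), THF, 0 °C → rt
Reagents that add atoms: none
Why: Mitsunobu esterification in which only the carboxylic acid (pKa about 4.5) is ionised by the betaine, so the free phenol needs no protection, and SN2 displacement at the primary allylic C10 oxyphosphonium touches no stereocentre and keeps the E-alkene.

**Step 8**
Reactants: 14 10-O-[(E)-p-coumaroyl]-1β-O-[(3S)-3-methylpentanoyl]-genipin-11-al
Product: 17 7β,8α-dihydroxy-7,8-dihydro derivative of 14 (10-O-coumaroyl, 11-al), via β-epoxide 15 (not isolated), via dioxolanylium cation 16 (not isolated)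
Conditions: DMDO (1.2 eq), acetone, −20 °C; evaporate at 0 °C; then CSA (10 mol%), THF–H2O (20:1), 0 °C → rt
Reagents that add atoms: dimethyldioxirane CC1(C)OO1; water O
Why: DMDO epoxidises only the electron-rich trisubstituted C7=C8 from the convex β-face (C3=C4 and the cinnamate are deactivated by conjugation), setting 7β-O by substrate control, and acid then triggers 5-exo neighbouring-group opening at tertiary C8 by the ester carbonyl with inversion (8α-O) followed by hydrolysis of the dioxolan-2-ylium to the primary C10 ester (epoxy-ester/acyloxonium, Woodward–Prévost-type anti-dihydroxylation).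

**Step 9**
Reactants: 17 7β,8α-diol 11-aldehyde
Product: 18 CNP0241834.1, [(1S,4aS,6S,7R,7aS)-6,7-dihydroxy-4-(hydroxymethyl)-1-{[(3S)-3-methylpentanoyl]oxy}-1,4a,5,6,7,7a-hexahydrocyclopenta[c]pyran-7-yl]methyl (2E)-3-(4-hydroxyphenyl)prop-2-enoate
Conditions: NaBH4 (1.0 eq), CeCl3·7H2O (1.0 eq), MeOH–THF (1:3), −60 °C; pH 7 buffer
Reagents that add atoms: none
Why: Luche reduction, in which CeCl3-activated NaBH4 reduces the aldehyde 1,2 within minutes at −60 °C while the acylal, the cinnamate ester and the enol ether are untouched, and no stereocentre is formed.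

**Compound list**
1 | genipin, methyl (1R,4aS,7aS)-1-hydroxy-7-(hydroxymethyl)-1,4a,5,7a-tetrahydrocyclopenta[c]pyran-4-carboxylate | O[C@@H]1OC=C(C(=O)OC)[C@H]2CC=C(CO)[C@@H]12 | starting material
2 | 10-O-TBS-genipin (not isolated) | O[C@@H]1OC=C(C(=O)OC)[C@H]2CC=C(CO[Si](C)(C)C(C)(C)C)[C@@H]12 | intermediate
3 | 1-O-TMS-10-O-TBS-genipin (1β-OSiMe3) | C[Si](C)(C)O[C@@H]1OC=C(C(=O)OC)[C@H]2CC=C(CO[Si](C)(C)C(C)(C)C)[C@@H]12 | intermediate
4 | 1-O-TMS-10-O-TBS-genipin-11-ol (C4 CH2OH) | C[Si](C)(C)O[C@@H]1OC=C(CO)[C@H]2CC=C(CO[Si](C)(C)C(C)(C)C)[C@@H]12 | intermediate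
5 | 1-O-TMS-10-O-TBS-genipin-11-al (not isolated) | C[Si](C)(C)O[C@@H]1OC=C(C=O)[C@H]2CC=C(CO[Si](C)(C)C(C)(C)C)[C@@H]12 | intermediate
6 | 10-O-TBS-genipin-11-al, (1R,4aS,7aS)-7-(TBSOCH2)-1-hydroxy-1,4a,5,7a-tetrahydrocyclopenta[c]pyran-4-carbaldehyde | O[C@@H]1OC=C(C=O)[C@H]2CC=C(CO[Si](C)(C)C(C)(C)C)[C@@H]12 | intermediate
7 | (S)-2-methylbutanoic acid | CC[C@H](C)C(=O)O | starting material
8 | (S)-2-methylbutanoyl chloride (not isolated) | CC[C@H](C)C(=O)Cl | intermediate
9 | (3S)-1-diazo-3-methylpentan-2-one | CC[C@H](C)C(=O)C=[N+]=[N-] | intermediate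
10 | (S)-sec-butylketene, (3S)-3-methylpent-1-en-1-one (not isolated) | CC[C@H](C)C=C=O | intermediate
11 | 1β-O-[(3S)-3-methylpentanoyl]-10-O-TBS-genipin-11-al | CC[C@H](C)CC(=O)O[C@@H]1OC=C(C=O)[C@H]2CC=C(CO[Si](C)(C)C(C)(C)C)[C@@H]12 | intermediate
12 | 1β-O-[(3S)-3-methylpentanoyl]-genipin-11-al (C10–OH free) | CC[C@H](C)CC(=O)O[C@@H]1OC=C(C=O)[C@H]2CC=C(CO)[C@@H]12 | intermediate
13 | (E)-p-coumaric acid | OC(=O)/C=C/c1ccc(O)cc1 | starting material
14 | 10-O-[(E)-p-coumaroyl]-1β-O-[(3S)-3-methylpentanoyl]-genipin-11-al | CC[C@H](C)CC(=O)O[C@@H]1OC=C(C=O)[C@H]2CC=C(COC(=O)/C=C/c3ccc(O)cc3)[C@@H]12 | intermediate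
15 | 7β,8β-epoxide of 14, oxirane O on the H-5/H-9 face (not isolated) | CC[C@H](C)CC(=O)O[C@@H]1OC=C(C=O)[C@H]2C[C@@H]3O[C@]3(COC(=O)/C=C/c4ccc(O)cc4)[C@@H]12 | intermediate
16 | spiro-1,3-dioxolan-2-ylium cation: C8–O(α) and C10–O bridged by the (E)-4-hydroxystyryl carbenium carbon, 7β-OH (not isolated) | CC[C@H](C)CC(=O)O[C@@H]1OC=C(C=O)[C@H]2C[C@H](O)[C@]3(CO[C+](/C=C/c4ccc(O)cc4)O3)[C@@H]12 | intermediate
17 | 7β,8α-dihydroxy-10-O-[(E)-p-coumaroyl]-1β-O-[(3S)-3-methylpentanoyl]-7,8-dihydrogenipin-11-al | CC[C@H](C)CC(=O)O[C@@H]1OC=C(C=O)[C@H]2C[C@H](O)[C@](O)(COC(=O)/C=C/c3ccc(O)cc3)[C@@H]12 | intermediate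
18 | CNP0241834.1 (1β-O-acyl, 7β-OH, 8α-OH, 10-O-coumaroyl, 11-OH) | CC[C@H](C)CC(=O)O[C@@H]1OC=C(CO)[C@H]2C[C@H](O)[C@](O)(COC(=O)/C=C/c3ccc(O)cc3)[C@@H]12 | target

**Totals and risks**
Total step count: 9 (eight on the genipin line plus one for the diazoketone). Longest linear sequence: 8 (steps 1, 2, 3, 5, 6, 7, 8, 9).

Step 5 (the proposed new step) may fail through ketene dimerisation, carbene O–H insertion, or sluggish acylation of the hindered hemiacetal. The fallback uses known chemistry; it sets out from diazoketone 9 and lactol 6 and comes back at 11. Silver benzoate/Et3N-catalysed Wolff rearrangement of 9 in THF–water gives (3S)-3-methylpentanoic acid F1 (classical Arndt–Eistert homologation, retention). Steglich esterification of lactol 6 with F1 (DCC, DMAP, CH2Cl2, 0 °C) then gives 11.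

Step 7 may fail through phenol O-alkylation or low conversion with the unprotected phenolic acid. The fallback sets out from 12 and comes back at 14. Appel bromination (CBr4, PPh3, CH2Cl2, 0 °C) gives the primary allylic bromide F2. SN2 alkylation of caesium p-coumarate (13 with 0.5 eq Cs2CO3, DMF, rt; only the carboxylic acid is ionised) then gives 14.

Step 8 may fail through oxidation of the free phenol or aldehyde by DMDO, incomplete β-face selectivity, or decomposition in the one-pot acid stage. The fallback sets out from 12, before the phenol is present, and comes back at 15 and then 17. Hydroxyl-directed epoxidation of 12 with VO(acac)2/t-BuOOH (CH2Cl2, 0 °C) gives the 7β,8β-epoxy alcohol F3, which can be separated from any α-epoxide. Mitsunobu esterification of F3 with 13 gives 15 as an isolated, purified compound. Its opening is then run as a separate step (CSA in wet THF, or BF3·OEt2 at −40 °C followed by water) to reach 17.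

**Further compounds**
F1 | step 5 | (3S)-3-methylpentanoic acid | CC[C@H](C)CC(=O)O
F2 | step 7 | 10-bromo-10-deoxy-1β-O-[(3S)-3-methylpentanoyl]-genipin-11-al | CC[C@H](C)CC(=O)O[C@@H]1OC=C(C=O)[C@H]2CC=C(CBr)[C@@H]12
F3 | step 8 | 7β,8β-epoxy-1β-O-[(3S)-3-methylpentanoyl]-7,8-dihydrogenipin-11-al (C10–OH free) | CC[C@H](C)CC(=O)O[C@@H]1OC=C(C=O)[C@H]2C[C@@H]3O[C@]3(CO)[C@@H]12
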